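In the alder vessel starting material and second reagent stand together from the start while partner runs in over 6.0 min; alder has been followed to 12.0 min, and birch differs from it in its second reagent.

| flask | starting material | partner | second reagent | third reagent | remark | time |
|---|---|---|---|---|---|---|
| alder | 0.20 M | 0.95 equiv (fed, over 6.0 min) | 2 equiv | 1.5 equiv | the very flask that is asked about, followed so far; the fed solution adds 0.20 times the starting volume |  |
| birch | 0.20 M | 0.95 equiv (fed, over 6.0 min) | 1.3 equiv | 1.5 equiv | run made earlier; the fed solution adds 0.20 times the starting volume |  |
| flask | 0.20 M | 0.950 equiv (fed, over 6.0 min) | 2.00 equiv | 1.50 equiv | the fed solution adds 0.20 times the starting volume | 30 min |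

- alder (time / min: target / %, side product / %): 0.833: 0, 4.4; 2.50: 0, 9.8; 4.00: 0, 15.4; 6.00: 0, 21.2; 10.0: 0.3, 28.7; 12.0: 0.3, 32.7
- birch (time / min: target / %, side product / %): 5.00: 0, 12.9; 10.0: 0.7, 20.1; 15.0: 0.8, 25.1; 20.0: 0.5, 28.5; 25.0: 1.0, 31.2; 30.0: 1.8, 34.2

(scatter of a reading: 0.5 percentage points)

- amount of target in the flask at 30 min, in percent of the starting material charged
- amount of side product in the flask at 30 min, in percent of the starting material charged
- amount of intermediate A in the flask at 30 min, in percent of the starting material charged
- concentration of second reagent at 30 min, in M

- charges are per starting volume, the dose included; the dosed solution carries all of it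

Read as two drains on starting material, the runs can be described by one number for how the drains share it. Alder's first reading gives side product forming at 0.0528 min⁻¹ of the charge, with that reading's scatter. Birch's side-product slope from 20.0 min to 30.0 min is 0.00570 min⁻¹. Taking the rate as proportional to both reactants, and allowing for dilution and spent second reagent, the estimate for birch is 26.2% of its starting material at 25.0 min. Setting side product against the remainder, taken to have gone through partner, gives 0.733. Scaled to alder's second reagent, this gives 1.13: the split number Φ, side product formed per part of starting material taken by partner, a selectivity factor.

Φ puts alder's starting material at 38.3% at 12.0 min. Decay at that moment's rate, 0.0695 min⁻¹, leaves 11.0% at 30 min. My reckoning is therefore side product 47.2%, 41.9% through partner, and second reagent 0.255 M after what side product takes. One number is not enough, however: Φ does not say how far partner's share has moved on towards target.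

The forecast gives target 1.5%, side product 48%, intermediate A 35% and second reagent 0.25 M, holding that “Target barely appears and lags”.

The flask gives target 2.93%, side product 45.8%, intermediate A 33.6% and second reagent 0.245 M.

    third reagent + intermediate B → target (k = 0.190 L mol⁻¹ min⁻¹)
    starting material + partner → intermediate A (k = 0.340 L mol⁻¹ min⁻¹)
    second reagent + intermediate A → intermediate B (k = 0.0410 L mol⁻¹ min⁻¹)
    starting material + second reagent → side product (k = 0.120 L mol⁻¹ min⁻¹)

In alder at 30.0 min, side product stands at 45.8% against 41.1% turned over through partner, a split of 1.11. At that moment in alder the side-product step consumes starting material at 0.96 of the partner step's rate. Scaling Φ to 1.60 equiv of partner gives 0.669, and that neighbour holds 38.1% side product with 5.80% starting material left, a split of 0.679.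

The numbers in the tables were computed for substances that don't exist; the scatter is artificial.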